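**Assumption:** the decalin is numbered as in drimane (C3 carbinol, C4 gem-dimethyl, C5/C10 ring fusion, C7=C8, C9 bearing C11H2–O; α = face opposite the C10 methyl), and racemic 11 is drawn as the enantiomer that leads to the target.

**Retrosynthetic overview**
1. Target 12 ⇐ racemic 3-ketone 11: an (S)-CBS reduction sets C3 and picks out one enantiomer, the other half leaving as a separable diastereomer.
2. 11 ⇐ acyclic (2Z,6E) tertiary α-keto mesylate 9: the α-keto cation (enolonium) at C4 is captured by the C5=C10 alkene (ring A, C4–C5), then C9–C10 closes ring B, in one step.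
3. 9 ⇐ α-ketol 8 ⇐ allylic bromide 5 + dianion of 3-hydroxy-3-methylbutan-2-one (C1–C2 bond).
4. 5 ⇐ scopoletin neryl ether 3 (SeO2 oxidation, Appel) ⇐ scopoletin 1 + nerol 2 (Mitsunobu).

**Route**

Step 1
Reactants: 1 scopoletin (7-hydroxy-6-methoxy-2H-chromen-2-one); 2 nerol ((2Z)-3,7-dimethylocta-2,6-dien-1-ol)
Product: 3 scopoletin neryl ether 7-[(2Z)-3,7-dimethylocta-2,6-dienyloxy]-6-methoxy-2H-chromen-2-one
Conditions: PPh3, DIAD, THF, 0 °C to rt
Reagents that add atoms: none
Why: Mitsunobu etherification, in which the acidic 7-OH of scopoletin displaces the activated primary allylic alcohol by SN2 and leaves the (2Z) alkene geometry untouched.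

Step 2
Reactants: 3 scopoletin neryl ether
Product: 4 allylic alcohol 7-[(2Z,6E)-8-hydroxy-3,7-dimethylocta-2,6-dienyloxy]-6-methoxy-2H-chromen-2-one
Conditions: SeO2 (0.3 equiv), t-BuOOH (3 equiv), salicylic acid (0.1 equiv), CH2Cl2, 0 °C to rt
Reagents that add atoms: tert-butyl hydroperoxide, CC(C)(C)OO (the oxygen atom, passed on through catalytic SeO2, O=[Se]=O)
Why: Catalytic SeO2 allylic oxidation (ene reaction then [2,3]-shift) attacks only the electron-rich terminal alkene and gives the (E)-allylic alcohol, fixing the (6E) geometry that later gives the trans ring fusion.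

Step 3
Reactants: 4 allylic alcohol
Product: 5 allylic bromide 7-[(2Z,6E)-8-bromo-3,7-dimethylocta-2,6-dienyloxy]-6-methoxy-2H-chromen-2-one
Conditions: CBr4, PPh3, CH2Cl2, 0 °C
Reagents that add atoms: tetrabromomethane, BrC(Br)(Br)Br
Why: Appel bromination converts the primary allylic alcohol to the bromide by SN2 at 0 °C without allylic transposition or loss of either alkene geometry.

Step 4
Reactants: 5 allylic bromide; 6 3-hydroxy-3-methylbutan-2-one
Product: 8 acyclic α-ketol 7-[(2Z,6E)-11-hydroxy-3,7,11-trimethyl-10-oxododeca-2,6-dienyloxy]-6-methoxy-2H-chromen-2-one, via dilithium enolate-alkoxide 7 (not isolated)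
Conditions: 6 (1.5 equiv), LiN(iPr)2 (3.2 equiv, commercial solution), THF, −78 °C; then 5, DMPU, −78 to −40 °C; then H2O
Reagents that add atoms: none
Why: Enolate alkylation, in which 6 can enolise only at its methyl group, so its dianion is expected to alkylate the reactive allylic bromide by SN2 at low temperature faster than it adds to the electron-rich alkoxycoumarin lactone, placing the ketone at C3 and the future leaving group at C4.

Step 5
Reactants: 8 acyclic α-ketol
Product: 9 tertiary α-keto mesylate (6E,10Z)-12-[(6-methoxy-2-oxo-2H-chromen-7-yl)oxy]-2,6,10-trimethyl-3-oxododeca-6,10-dien-2-yl methanesulfonate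
Conditions: MsCl, Et3N, CH2Cl2, −20 to 0 °C; cold work-up and short silica plug
Reagents that add atoms: methanesulfonyl chloride, CS(=O)(=O)Cl
Why: Sulfene-type mesylation (MsCl/Et3N) works on tertiary alcohols, and the adjacent carbonyl slows ionisation enough for the tertiary α-keto mesylate to be handled.

Step 6
Reactants: 9 tertiary α-keto mesylate
Product: 11 racemic (1R*,4aR*,8aS*)-ketone 7-{[2,5,5,8a-tetramethyl-6-oxo-1,4,4a,5,6,7,8,8a-octahydronaphthalen-1-yl]methoxy}-6-methoxy-2H-chromen-2-one, via α-keto carbenium mesylate ion pair 10 (not isolated)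
Conditions: (CF3)2CHOH/CH2Cl2 (4:1, 0.005 M), 2,6-di-tert-butyl-4-methylpyridine (1.5 equiv), 0 to 25 °C; AgNO3-impregnated silica to remove the minor exocyclic-alkene isomer
Reagents that add atoms: none
Why: Proposed new method: tertiary α-keto mesylates are known to ionise in fluorinated alcohols to α-keto carbenium ions, and here that cation at C4 (the α-carbon of the C3 ketone, used as an electrophile) is trapped by the C5=C10 alkene in a 6-endo Markovnikov closure of ring A, after which the C10 cation is trapped by the C8=C9 alkene to close ring B; chair–chair folding turns the (6E) alkene into the trans ring fusion and the (2Z) alkene into an axial C9–CH2OAr trans to the C10 methyl, and E1 loss of the axial C7 proton gives the C7=C8 alkene because the equatorial C9–H cannot align; the closest known reactions are epoxide- or sulfonate-initiated cation–olefin polycyclisations, including those run in (CF3)2CHOH, and the hindered pyridine only scavenges MsOH so no oxyallyl pathway opens.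

Step 7
Reactants: 11 racemic (1R*,4aR*,8aS*)-ketone
Product: 12 target 7-{[(1R,4aR,6R,8aS)-6-hydroxy-2,5,5,8a-tetramethyl-1,4,4a,5,6,7,8,8a-octahydronaphthalen-1-yl]methoxy}-6-methoxy-2H-chromen-2-one
Conditions: (S)-2-methyl-CBS-oxazaborolidine (1.0 equiv, precomplexed), BH3·SMe2 (1.0 equiv), CH2Cl2, −20 °C; MeOH quench; silica chromatography to separate the diastereomeric alcohol
Reagents that add atoms: none
Why: Corey–Bakshi–Shibata reduction under reagent control, in which the (S)-catalyst (large group = quaternary C4, small = C2H2) delivers hydride to the same absolute face of C3 in both enantiomers of 11, giving the (3R) axial 3α-alcohol 12 from the (1R,4aR,8aS) ketone and a separable equatorial-alcohol diastereomer from its mirror image; the enantiomer of 12 could form only against both catalyst and substrate bias, so the isolated axial alcohol is a single enantiomer (at most half of 11 is used).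

**Compound list**
1 | scopoletin (7-hydroxy-6-methoxy-2H-chromen-2-one) | COc1cc2ccc(=O)oc2cc1O | starting material
2 | nerol ((2Z)-3,7-dimethylocta-2,6-dien-1-ol) | OC/C=C(C)\CCC=C(C)C | starting material
3 | 7-[(2Z)-3,7-dimethylocta-2,6-dienyloxy]-6-methoxy-2H-chromen-2-one | COc1cc2ccc(=O)oc2cc1OC/C=C(C)\CCC=C(C)C | intermediate
4 | 7-[(2Z,6E)-8-hydroxy-3,7-dimethylocta-2,6-dienyloxy]-6-methoxy-2H-chromen-2-one | COc1cc2ccc(=O)oc2cc1OC/C=C(C)\CC/C=C(C)/CO | intermediate
5 | 7-[(2Z,6E)-8-bromo-3,7-dimethylocta-2,6-dienyloxy]-6-methoxy-2H-chromen-2-one | COc1cc2ccc(=O)oc2cc1OC/C=C(C)\CC/C=C(C)/CBr | intermediate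
6 | 3-hydroxy-3-methylbutan-2-one | CC(=O)C(C)(C)O | starting material
7 | dilithium 3-methylbut-1-ene-2,3-diolate (enolate-alkoxide of 6; not isolated) | [Li+].[Li+].C=C([O-])C(C)(C)[O-] | intermediate
8 | 7-[(2Z,6E)-11-hydroxy-3,7,11-trimethyl-10-oxododeca-2,6-dienyloxy]-6-methoxy-2H-chromen-2-one | COc1cc2ccc(=O)oc2cc1OC/C=C(C)\CC/C=C(C)/CCC(=O)C(C)(C)O | intermediate
9 | (6E,10Z)-12-[(6-methoxy-2-oxo-2H-chromen-7-yl)oxy]-2,6,10-trimethyl-3-oxododeca-6,10-dien-2-yl methanesulfonate | COc1cc2ccc(=O)oc2cc1OC/C=C(C)\CC/C=C(C)/CCC(=O)C(C)(C)OS(C)(=O)=O | intermediate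
10 | tertiary α-keto carbenium ion of 9 (cation at future C4) paired with methanesulfonate; not isolated | COc1cc2ccc(=O)oc2cc1OC/C=C(C)\CC/C=C(C)/CCC(=O)[C+](C)C.CS(=O)(=O)[O-] | intermediate
11 | racemic 7-{[(1R*,4aR*,8aS*)-2,5,5,8a-tetramethyl-6-oxo-1,4,4a,5,6,7,8,8a-octahydronaphthalen-1-yl]methoxy}-6-methoxy-2H-chromen-2-one (drawn: 1R,4aR,8aS; mirror image present 1:1) | COc1cc2ccc(=O)oc2cc1OC[C@@H]1C(C)=CC[C@H]2C(C)(C)C(=O)CC[C@]12C | intermediate
12 | 7-{[(1R,4aR,6R,8aS)-6-hydroxy-2,5,5,8a-tetramethyl-1,4,4a,5,6,7,8,8a-octahydronaphthalen-1-yl]methoxy}-6-methoxy-2H-chromen-2-one (CNP0218138.2) | COc1cc2ccc(=O)oc2cc1OC[C@@H]1C(C)=CC[C@H]2C(C)(C)[C@H](O)CC[C@]12C | target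

**Totals**
Total steps: 7. Longest linear sequence: 7 (from 1 and 2; 6 enters at step 4).

**Steps most likely to fail**

Step 6 (key bicyclisation). The α-keto cation may lose a proton to the isopropenyl ketone, stop after ring A, or the allylic aryl ether may ionise; some exocyclic alkene is also expected. The fallback replaces the two-electron cation by its one-electron counterpart and sets out from 9. SmI2 in THF at −78 °C cleaves the C–OMs bond to the regiodefined samarium enolate, and trapping with TMSCl/Et3N gives the trimethylsilyl enol ether 7-[(2Z,6E)-3,7,11-trimethyl-10-(trimethylsilyloxy)dodeca-2,6,10-trienyloxy]-6-methoxy-2H-chromen-2-one F1. Oxidation of F1 with Cu(OTf)2/Cu2O in MeCN at 0 °C gives the enol-ether radical cation, an electrophilic tertiary α-keto radical. This closes ring A and then ring B in two 6-endo steps, and divalent copper oxidises the C8 radical to the alkene. The route is rejoined at 11.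

Step 4 (dianion alkylation beside a coumarin lactone). The enolate may add to the lactone or its C3=C4 bond. The fallback avoids strong base and sets out from 5. CuI (cat.), K2CO3 and NaI in DMF couple 5 with 2-methylbut-3-yn-2-ol to give the skipped enyne carbinol 7-[(2Z,6E)-11-hydroxy-3,7,11-trimethyldodeca-2,6-dien-9-ynyloxy]-6-methoxy-2H-chromen-2-one F2. AgOAc (cat.), DBU and CO2 (1 atm) in MeCN then close the (Z)-alkylidene cyclic carbonate 4-{(3E,7Z)-9-[(6-methoxy-2-oxo-2H-chromen-7-yl)oxy]-3,7-dimethylnona-3,7-dienylidene}-5,5-dimethyl-1,3-dioxolan-2-one F3. Mild hydrolysis (K2CO3, MeOH/H2O) releases CO2 and the enol tautomerises to the ketone next to the carbinol carbon. The route is rejoined at 8.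

Step 7 (catalyst-controlled reduction in the mismatched sense). For the wanted enantiomer the catalyst must force equatorial hydride delivery, and uncatalysed borane may instead give the 3β-epimer, lowering the yield though not the enantiopurity. The fallback sets out from racemic 11 and uses substrate control followed by resolution. LiBH(sec-Bu)3 in THF at −78 °C attacks equatorially and gives the racemic axial alcohol, that is 12 together with its mirror image 7-{[(1S,4aS,6S,8aR)-6-hydroxy-2,5,5,8a-tetramethyl-1,4,4a,5,6,7,8,8a-octahydronaphthalen-1-yl]methoxy}-6-methoxy-2H-chromen-2-one F4. Preparative chromatography on a chiral stationary phase (amylose tris(3,5-dimethylphenylcarbamate)) removes F4. The route is rejoined at 12.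

Further compounds
F1 | step 6 | 7-[(2Z,6E)-3,7,11-trimethyl-10-(trimethylsilyloxy)dodeca-2,6,10-trienyloxy]-6-methoxy-2H-chromen-2-one | COc1cc2ccc(=O)oc2cc1OC/C=C(C)\CC/C=C(C)/CCC(O[Si](C)(C)C)=C(C)C
F2 | step 4 | 7-[(2Z,6E)-11-hydroxy-3,7,11-trimethyldodeca-2,6-dien-9-ynyloxy]-6-methoxy-2H-chromen-2-one | COc1cc2ccc(=O)oc2cc1OC/C=C(C)\CC/C=C(C)/CC#CC(C)(C)O
F3 | step 4 | 4-{(3E,7Z)-9-[(6-methoxy-2-oxo-2H-chromen-7-yl)oxy]-3,7-dimethylnona-3,7-dienylidene}-5,5-dimethyl-1,3-dioxolan-2-one (Z at the ring alkylidene) | COc1cc2ccc(=O)oc2cc1OC/C=C(C)\CC/C=C(C)/C/C=C1\OC(=O)OC1(C)C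
F4 | step 7 | 7-{[(1S,4aS,6S,8aR)-6-hydroxy-2,5,5,8a-tetramethyl-1,4,4a,5,6,7,8,8a-octahydronaphthalen-1-yl]methoxy}-6-methoxy-2H-chromen-2-one (mirror image of 12) | COc1cc2ccc(=O)oc2cc1OC[C@H]1C(C)=CC[C@@H]2C(C)(C)[C@@H](O)CC[C@@]12C
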